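**Assumption:** 2-methylallylmagnesium chloride (THF solution), tributyl(2-methylallyl)stannane and 3-(benzyloxy)-4-methoxybenzoic acid are bought; labels C1–C10 are the ten ring carbons of the target (C2/C6 ring fusion, C3/C4 oxirane, C7 i-Pr, C8 ester, C10 carbinol).

## Retrosynthetic overview

1. Target 18 ⇐ O-debenzylation, C10-OH-directed epoxidation of C3=C4, acylation of C8-OH ⇐ hydroazulene diol 14.
2. 14 ⇐ ring-closing metathesis (cyclopentene) ⇐ vinyl/methallyl cycloheptanediol 13 ⇐ DIBAL/Wittig opening of bridged lactone 10.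
3. 10 ⇐ key step: malonate-to-oxirane 7-endo C-alkylation (C2–C1) with in-situ lactonisation (C10–O–C3) and loss of the spare ester; the cycloheptane and the γ-lactone form together and lock C2 to C10 ⇐ acyclic epoxy malonate 8.
4. 8 ⇐ OH-directed epoxidation (C10) ⇐ Keck methallylation (C8) ⇐ enamine Michael addition of 3-methylbutanal (C7, C6) to alkylidene malonate 3 ⇐ ethoxymethylene malonate + methallyl Grignard.
5. Ring order: cycloheptane + γ-lactone (step 5), lactone opened (steps 6–7), cyclopentene (step 8), oxirane (step 10).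

## Route

**Step 1**
Reactants: 1 2-methylallylmagnesium chloride; 2 diethyl 2-(ethoxymethylidene)propanedioate
Product: 3 diethyl 2-(3-methylbut-3-en-1-ylidene)propanedioate
Conditions: THF, −78 → −20 °C (1 added to 2); aq NH4Cl
Reagents that add atoms: none
Why: Conjugate addition–elimination of the allylic Grignard reagent on the alkoxymethylene malonate expels ethoxide and gives the alkylidene malonate; no stereocentre is formed.

**Step 2**
Reactants: 3 diethyl 2-(3-methylbut-3-en-1-ylidene)propanedioate; 4 3-methylbutanal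
Product: 5 diethyl 2-[(4S,5S)-5-formyl-2,6-dimethylhept-1-en-4-yl]propanedioate
Conditions: (R)-α,α-diphenylprolinol TMS ether (20 mol %), PhCO2H (20 mol %), toluene, 0 °C → rt
Reagents that add atoms: none
Why: Enamine-catalysed (Hayashi–Jørgensen) Michael addition, in which the anti-enamine of 4 adds through its unshielded face via the acyclic synclinal transition state, sets C7 and the syn-related C6 in one event.

**Step 3**
Reactants: 5 diethyl 2-[(4S,5S)-5-formyl-2,6-dimethylhept-1-en-4-yl]propanedioate; 6 tributyl(2-methylprop-2-en-1-yl)stannane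
Product: 7 diethyl 2-[(4S,5S,6R)-6-hydroxy-2,8-dimethyl-5-(propan-2-yl)nona-1,8-dien-4-yl]propanedioate
Conditions: (R)-BINOL (20 mol %), Ti(OiPr)4 (10 mol %), 4 Å MS, CH2Cl2, −20 °C
Reagents that add atoms: none
Why: Keck asymmetric allylation, in which the (R)-BINOL–Ti Lewis acid sends the methallylstannane to the Re face of the aldehyde (catalyst control over the Felkin bias), gives the (R)-carbinol at C8 under neutral conditions that leave the malonate untouched.

**Step 4**
Reactants: 7 diethyl 2-[(4S,5S,6R)-6-hydroxy-2,8-dimethyl-5-(propan-2-yl)nona-1,8-dien-4-yl]propanedioate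
Product: 8 diethyl 2-[(4S,5S,6R)-6-hydroxy-2-methyl-7-[(2S)-2-methyloxiran-2-yl]-5-(propan-2-yl)hept-1-en-4-yl]propanedioate
Conditions: VO(acac)2 (5 mol %), t-BuOOH, CH2Cl2, 0 °C
Reagents that add atoms: tert-butyl hydroperoxide, CC(C)(C)OO
Why: Hydroxyl-directed vanadium epoxidation, in which the C8 vanadate delivers oxygen only to the homoallylic 2-methylallyl group through a chair-like transition state with the C7 chain equatorial, gives the 1,3-syn epoxy alcohol (new C10 centre) and leaves the remote methallyl group on C6 alone.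

**Step 5**
Reactants: 8 diethyl 2-[(4S,5S,6R)-6-hydroxy-2-methyl-7-[(2S)-2-methyloxiran-2-yl]-5-(propan-2-yl)hept-1-en-4-yl]propanedioate
Product: 10 (1S,2S,3S,4R,6R)-4-hydroxy-6-methyl-2-(2-methylprop-2-en-1-yl)-3-(propan-2-yl)-7-oxabicyclo[4.2.1]nonan-8-one, via ethoxycarbonyl lactone 9 (not isolated)
Conditions: Cs2CO3 (0.3 equiv), DMSO (0.005 M), 80 °C; then LiCl, H2O, 150 °C; aq HCl work-up
Reagents that add atoms: none
Why: Proposed new method: the caesium malonate attacks the unhindered CH2 end of the 2,2-disubstituted oxirane (7-endo, because the exo mode would need SN2 at a quaternary carbon) to close the cycloheptane, the tertiary alkoxide so formed lactonises onto the ester on its own face, and Krapcho loss of the other ester leaves C2–H, so the bridge fixes C2 cis to the C10 oxygen set in step 4; the closest known reaction type is the malonate–epoxide alkylation/γ-lactonisation followed by Krapcho dealkoxycarbonylation.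

**Step 6**
Reactants: 10 (1S,2S,3S,4R,6R)-4-hydroxy-6-methyl-2-(2-methylprop-2-en-1-yl)-3-(propan-2-yl)-7-oxabicyclo[4.2.1]nonan-8-one
Product: 11 (1S,2S,3S,4R,6R)-6-methyl-2-(2-methylprop-2-en-1-yl)-3-(propan-2-yl)-7-oxabicyclo[4.2.1]nonane-4,8-diol (lactol, both C8 epimers)
Conditions: DIBAL-H (2.5 equiv), CH2Cl2, −78 °C; Rochelle salt
Reagents that add atoms: none
Why: Partial hydride reduction of the γ-lactone stops at the aluminium acetal at −78 °C and gives the lactol without touching any stereocentre.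

**Step 7**
Reactants: 11 (1S,2S,3S,4R,6R)-6-methyl-2-(2-methylprop-2-en-1-yl)-3-(propan-2-yl)-7-oxabicyclo[4.2.1]nonane-4,8-diol; 12 methyltriphenylphosphonium bromide
Product: 13 (1R,3R,4S,5R,6R)-6-ethenyl-1-methyl-5-(2-methylprop-2-en-1-yl)-4-(propan-2-yl)cycloheptane-1,3-diol
Conditions: KOt-Bu, THF, 0 °C → rt
Reagents that add atoms: none
Why: Wittig methylenation of the ring-opened hydroxy aldehyde turns C3 into the vinyl group and frees the C10 hydroxyl; C2 stays in the trans arrangement to C6, which is also the thermodynamically preferred one.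

**Step 8**
Reactants: 13 (1R,3R,4S,5R,6R)-6-ethenyl-1-methyl-5-(2-methylprop-2-en-1-yl)-4-(propan-2-yl)cycloheptane-1,3-diol
Product: 14 (3aR,4S,5R,7R,8aS)-2,7-dimethyl-4-(propan-2-yl)-3,3a,4,5,6,7,8,8a-octahydroazulene-5,7-diol
Conditions: Grubbs II (5 mol %), CH2Cl2 (0.005 M), 40 °C
Reagents that add atoms: none
Why: Ring-closing metathesis of the vinyl and 2-methylallyl groups is the only productive pairing and gives the trisubstituted cyclopentene; the trans ring fusion follows from the C2 and C6 centres already in place.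

**Step 9**
Reactants: 14 (3aR,4S,5R,7R,8aS)-2,7-dimethyl-4-(propan-2-yl)-3,3a,4,5,6,7,8,8a-octahydroazulene-5,7-diol; 15 3-(benzyloxy)-4-methoxybenzoic acid
Product: 16 (3aR,4S,5R,7R,8aS)-7-hydroxy-2,7-dimethyl-4-(propan-2-yl)-3,3a,4,5,6,7,8,8a-octahydroazulen-5-yl 3-(benzyloxy)-4-methoxybenzoate
Conditions: DCC, DMAP, CH2Cl2, rt
Reagents that add atoms: none
Why: Steglich esterification acylates the secondary C8 hydroxyl with retention and leaves the tertiary C10 hydroxyl free.

**Step 10**
Reactants: 16 (3aR,4S,5R,7R,8aS)-7-hydroxy-2,7-dimethyl-4-(propan-2-yl)-3,3a,4,5,6,7,8,8a-octahydroazulen-5-yl 3-(benzyloxy)-4-methoxybenzoate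
Product: 17 (1S,2R,3aR,4S,5R,7R,8aS)-1,2-epoxy-7-hydroxy-2,7-dimethyl-4-(propan-2-yl)decahydroazulen-5-yl 3-(benzyloxy)-4-methoxybenzoate
Conditions: VO(acac)2 (10 mol %), t-BuOOH, toluene, rt
Reagents that add atoms: tert-butyl hydroperoxide, CC(C)(C)OO
Why: Hydroxyl-directed vanadium epoxidation from the bishomoallylic tertiary C10 alkoxide delivers oxygen to the face of C3=C4 that carries the C10 oxygen, and the syn epoxy alcohol cannot cyclise further because back-side attack is geometrically impossible.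

**Step 11**
Reactants: 17 (1S,2R,3aR,4S,5R,7R,8aS)-1,2-epoxy-7-hydroxy-2,7-dimethyl-4-(propan-2-yl)decahydroazulen-5-yl 3-(benzyloxy)-4-methoxybenzoate
Product: 18 (1S,2R,3aR,4S,5R,7R,8aS)-1,2-epoxy-7-hydroxy-2,7-dimethyl-4-(propan-2-yl)decahydroazulen-5-yl 3-hydroxy-4-methoxybenzoate (target)
Conditions: H2 (1 atm), 10% Pd/C, EtOAc, rt, short reaction time
Reagents that add atoms: none
Why: Hydrogenolysis of the aryl benzyl ether frees the phenol under neutral conditions that spare the non-benzylic trisubstituted oxirane and the ester.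

## Compound list

1 | 2-methylallylmagnesium chloride | CC(=C)C[Mg]Cl | starting material
2 | diethyl 2-(ethoxymethylidene)propanedioate | CCOC=C(C(=O)OCC)C(=O)OCC | starting material
3 | diethyl 2-(3-methylbut-3-en-1-ylidene)propanedioate | CC(=C)CC=C(C(=O)OCC)C(=O)OCC | intermediate
4 | 3-methylbutanal | CC(C)CC=O | starting material
5 | diethyl 2-[(4S,5S)-5-formyl-2,6-dimethylhept-1-en-4-yl]propanedioate | CCOC(=O)C(C(=O)OCC)[C@@H](CC(C)=C)[C@@H](C=O)C(C)C | intermediate
6 | tributyl(2-methylprop-2-en-1-yl)stannane | CCCC[Sn](CCCC)(CCCC)CC(C)=C | starting material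
7 | diethyl 2-[(4S,5S,6R)-6-hydroxy-2,8-dimethyl-5-(propan-2-yl)nona-1,8-dien-4-yl]propanedioate | CCOC(=O)C(C(=O)OCC)[C@@H](CC(C)=C)[C@@H]([C@H](O)CC(C)=C)C(C)C | intermediate
8 | diethyl 2-[(4S,5S,6R)-6-hydroxy-2-methyl-7-[(2S)-2-methyloxiran-2-yl]-5-(propan-2-yl)hept-1-en-4-yl]propanedioate | CCOC(=O)C(C(=O)OCC)[C@@H](CC(C)=C)[C@@H]([C@H](O)C[C@@]1(C)CO1)C(C)C | intermediate
9 | ethyl (1S,2S,3S,4R,6R)-4-hydroxy-6-methyl-2-(2-methylprop-2-en-1-yl)-8-oxo-3-(propan-2-yl)-7-oxabicyclo[4.2.1]nonane-1-carboxylate | O[C@@H]1C[C@]2(C)OC(=O)[C@](C2)(C(=O)OCC)[C@@H](CC(C)=C)[C@@H]1C(C)C | intermediate (not isolated)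
10 | (1S,2S,3S,4R,6R)-4-hydroxy-6-methyl-2-(2-methylprop-2-en-1-yl)-3-(propan-2-yl)-7-oxabicyclo[4.2.1]nonan-8-one | O[C@@H]1C[C@]2(C)OC(=O)[C@@H](C2)[C@@H](CC(C)=C)[C@@H]1C(C)C | intermediate
11 | (1S,2S,3S,4R,6R)-6-methyl-2-(2-methylprop-2-en-1-yl)-3-(propan-2-yl)-7-oxabicyclo[4.2.1]nonane-4,8-diol (lactol, C8 epimers) | O[C@@H]1C[C@]2(C)OC(O)[C@@H](C2)[C@@H](CC(C)=C)[C@@H]1C(C)C | intermediate
12 | methyltriphenylphosphonium bromide | C[P+](c1ccccc1)(c1ccccc1)c1ccccc1.[Br-] | starting material
13 | (1R,3R,4S,5R,6R)-6-ethenyl-1-methyl-5-(2-methylprop-2-en-1-yl)-4-(propan-2-yl)cycloheptane-1,3-diol | O[C@@H]1C[C@](C)(O)C[C@H](C=C)[C@@H](CC(C)=C)[C@@H]1C(C)C | intermediate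
14 | (3aR,4S,5R,7R,8aS)-2,7-dimethyl-4-(propan-2-yl)-3,3a,4,5,6,7,8,8a-octahydroazulene-5,7-diol | O[C@@H]1C[C@](C)(O)C[C@H]2[C@@H](CC(C)=C2)[C@@H]1C(C)C | intermediate
15 | 3-(benzyloxy)-4-methoxybenzoic acid | COc1ccc(C(=O)O)cc1OCc1ccccc1 | starting material
16 | (3aR,4S,5R,7R,8aS)-7-hydroxy-2,7-dimethyl-4-(propan-2-yl)-3,3a,4,5,6,7,8,8a-octahydroazulen-5-yl 3-(benzyloxy)-4-methoxybenzoate | COc1ccc(C(=O)O[C@@H]2C[C@](C)(O)C[C@H]3[C@@H](CC(C)=C3)[C@@H]2C(C)C)cc1OCc1ccccc1 | intermediate
17 | (1S,2R,3aR,4S,5R,7R,8aS)-1,2-epoxy-7-hydroxy-2,7-dimethyl-4-(propan-2-yl)decahydroazulen-5-yl 3-(benzyloxy)-4-methoxybenzoate | COc1ccc(C(=O)O[C@@H]2C[C@](C)(O)C[C@H]3[C@@H](C[C@@]4(C)O[C@@H]34)[C@@H]2C(C)C)cc1OCc1ccccc1 | intermediate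
18 | (1S,2R,3aR,4S,5R,7R,8aS)-1,2-epoxy-7-hydroxy-2,7-dimethyl-4-(propan-2-yl)decahydroazulen-5-yl 3-hydroxy-4-methoxybenzoate | COc1ccc(C(=O)O[C@@H]2C[C@](C)(O)C[C@H]3[C@@H](C[C@@]4(C)O[C@@H]34)[C@@H]2C(C)C)cc1O | target

## Step count and risks

Total step count: 11. Longest linear sequence: 11 steps (1/2 → 18).

**Step 2.** Alkyl-substituted alkylidene malonates are sluggish acceptors in enamine catalysis, and the skipped diene of 3 can drift into conjugation under amine catalysis. The fallback sets out from 3 and uses a Lewis-acid Mukaiyama–Michael addition instead. 3-Methylbutanoyl chloride and 2-methylpropane-2-thiol (Et3N) give S-tert-butyl 3-methylbutanethioate F1. LDA/Me3SiCl at −78 °C converts it into the (Z)-silyl ketene thioacetal F2. F2 adds to 3 under a Cu(II)–tert-butyl-bis(oxazoline) catalyst (the enantiomer and ketene-acetal geometry chosen for the syn adduct) with hexafluoroisopropanol in CH2Cl2 at −78 °C, giving thioester adduct F3. One equivalent of DIBAL-H at −78 °C reduces the thioester to the aldehyde, and the route is rejoined at 5.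

**Step 4.** The 1,3-induction of the vanadium epoxidation of a homoallylic alcohol may be modest, and the wrong C10 epimer would carry through step 5. The fallback sets out from 7 and replaces reagent delivery by a cyclisation. Boc2O/DMAP gives the tert-butyl carbonate F4. IBr in toluene at −85 °C closes it to the cis (1,3-syn) cyclic iodocarbonate F5, with both ring substituents equatorial. K2CO3 in methanol cleaves the carbonate and closes the oxirane, which rejoins the route at 8.

**Step 5.** The 7-endo attack of a hindered malonate on the oxirane may be slow, or may lose to oxygen attack by the C8 hydroxyl. The fallback sets out from 7, skipping 8, and closes the ring by a radical instead of an anion. Mn(OAc)3·2H2O in acetic acid at 70 °C generates the malonyl radical, which cyclises 7-endo onto the 2-methylallyl terminus. The tertiary radical is oxidised to the cation and captured by the ester on the same face, giving 9, this time isolated. The C10 epimers would have to be separated. LiCl/H2O/DMSO at 150 °C then gives 10, where the route is rejoined. This fallback makes no compound outside the list (F0).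

Further compounds
F1 | step 2 | S-tert-butyl 3-methylbutanethioate | CC(C)CC(=O)SC(C)(C)C
F2 | step 2 | (Z)-{[1-(tert-butylsulfanyl)-3-methylbut-1-en-1-yl]oxy}trimethylsilane | CC(C)/C=C(/O[Si](C)(C)C)SC(C)(C)C
F3 | step 2 | diethyl 2-[(4R,5S)-5-[(tert-butylsulfanyl)carbonyl]-2,6-dimethylhept-1-en-4-yl]propanedioate | CCOC(=O)C(C(=O)OCC)[C@@H](CC(C)=C)[C@@H](C(=O)SC(C)(C)C)C(C)C
F4 | step 4 | tert-butyl carbonate of alcohol 7 (C8–OBoc) | CCOC(=O)C(C(=O)OCC)[C@@H](CC(C)=C)[C@@H]([C@H](OC(=O)OC(C)(C)C)CC(C)=C)C(C)C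
F5 | step 4 | cis-4-(iodomethyl)-4-methyl-1,3-dioxan-2-one (cyclic iodocarbonate) formed from F4, attached at its C6 to the malonate chain | CCOC(=O)C(C(=O)OCC)[C@@H](CC(C)=C)[C@@H]([C@H]1C[C@@](C)(CI)OC(=O)O1)C(C)C
F0 | step 5 | none | none
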